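Its constants are assumed; the flask was simulated.

The vessel is a closed, stirred two-phase flask: the starting material sits in the first phase, and the reagent is charged to the second phase and reaches the reaction through step 3.

starting material 0.45 M; reagent in the second phase 1.12 M; time 30 min; volume of the second phase over the first 2.0

    reagent in the reaction phase ⇌ dormant form (K1 = 0.42, k1 = 0.22 min⁻¹)
    crystals ⇌ product, rate k2*(cs2 - [product]) while solid is left; crystals form when [product] > cs2 (cs2 = 17 mM, k2 = 15 min⁻¹)
    reagent in the reaction phase ⇌ reagent in the second phase, rate k3*([reagent in the reaction phase] - [reagent in the second phase]/K3) per volume of the first phase (K3 = 2.4, k3 = 0.090 min⁻¹)
    reagent in the reaction phase → decomposed reagent (k4 = 0.069 min⁻¹)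
    starting material + reagent in the reaction phase → product (k5 = 1.9 M⁻¹ min⁻¹)

1. how much product and crystals together there is at 30 min, in percent of the starting material charged
2. the change that raises the amount of product and crystals together at 30 min, in percent of the starting material charged most ("none" if none brings more than 2 percentage points) (teal / green / red / amber / none)
3. amount of product and crystals together at 30 min, in percent of the starting material charged, after amber

- teal: doubling the amount of reagent in the second phase, all else as stated
- green: doubling the transfer coefficient of step 3, all else as stated
- red: doubling the solubility in step 2, all else as stated
- amber: doubling the dissolution coefficient of step 2, all else as stated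

For whoever takes over: the reagent enters the first phase at an opening feed of

feed = transfer coefficient × 0.560 M ÷ partition ratio = 0.0210 M min⁻¹

Once there, it is caught by starting material, or it returns or decomposes, while the dormant form holds some back reversibly, so

(transfer coefficient + rate constant of step 4) ÷ rate constant of step 5 = 0.0837 M

is the crossing level: the [starting material] at which capture equals those two losses together. The captured share of the feed is [starting material] ÷ ([starting material] + crossing level), which is 84.3 % at the charge, so transfer opens as the rate-limiting step.

The second phase empties on a scale of 53.3 min, which lowers the mean feed over the run to 0.0161 M min⁻¹. Integrating the captured feed then gives

time to crossing = 31.6 min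

That is later than the 30 min reading, so I expect somewhat under 81.4 % of product and crystals then, with starting material still above the crossing.

Leave the crystals be: step 2 moves material between two counted forms and enters neither feed nor crossing, so I expect red and amber, which change step 2, to leave the total where it is. Teal doubles the feed at the same crossing, while green also lifts the crossing to 0.131 M, so I put teal first.

The forecast gives 75 %, teal as the best change and 75 % after amber, holding that "doubling the reagent charge roughly doubles the reaction-phase reagent level".

The flask gives 74.6 %, and 74.6 % after amber, with teal ahead at 24 percentage points against 18 points for green. At 30.0 min the flask holds 25.4 % of its starting material, above the crossing at 18.6 % of the charge, so the captured share is 57.7 %. The same flask read at 50 min holds 5.93 %, below the crossing, its captured share is down to 24.2 %, and product and crystals stand at 94.1 %.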